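**Retrosynthetic overview**
- Feature: on the pyrrole ring of the target, C2 and C3 each carry a bromine. Each of these C-Br bonds is traced back to a C-CO2H bond (ipso-bromodecarboxylation), so C2 and C3 become the two alkyne carbons of dimethyl acetylenedicarboxylate. The benzene ring with Br at C5 and C6 is 3,4-dibromoaniline.
- Disconnections: C2-Br and C3-Br lead back to the 2,3-diacid and then the 2,3-diester. C3-C3a (oxidative palladium C-H/C-H coupling) leads back to an N-aryl enamine diester. N1-C2 (aza-Michael addition) leads back to the aniline and the alkyne.
- Ring order: the benzene ring is bought. The pyrrole ring (N1, C2, C3, C3a, C7a) is the only ring formed, and it is closed at carbon in step 2.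

Key step: step 2

Remark: enamine 3 is written as the Z isomer (N-H hydrogen-bonded to the ester on the CH carbon). Any E isomer formed should equilibrate through the imine tautomer under the conditions of step 2, so the geometry is of no consequence.

Step 1
Reactants: 1 3,4-dibromoaniline; 2 dimethyl acetylenedicarboxylate
Product: 3 dimethyl (Z)-2-(3,4-dibromoanilino)but-2-enedioate
Conditions: MeOH, 0 °C to rt
Reagents that add atoms: none
Why: Aza-Michael (conjugate) addition of the aniline nitrogen to the electron-poor alkyne, followed by proton transfer, should give the push-pull enamine, with the Z isomer held by an N-H···O=C hydrogen bond; no stereocenter is formed.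

Step 2
Reactants: 3 dimethyl (Z)-2-(3,4-dibromoanilino)but-2-enedioate
Product: 4 dimethyl 5,6-dibromo-1H-indole-2,3-dicarboxylate
Conditions: Pd(OAc)2 (10 mol %), Cu(OAc)2 (2.5 equiv), N,N-dimethylacetamide/pivalic acid 4:1, 120 °C, argon
Reagents that add atoms: none
Why: Divalent palladium from Pd(OAc)2 should palladate the nucleophilic CH carbon of the enamine, and carboxylate-assisted concerted metalation-deprotonation of an ortho aryl C-H then gives a six-membered azapalladacycle; reductive elimination forms the C3-C3a bond and Cu(OAc)2 returns zerovalent palladium to the divalent state. The closest known reaction type is the Pd(OAc)2-catalysed oxidative cyclization of N-aryl enamino esters and of aniline-acetylenedicarboxylate adducts to indole carboxylates, an intramolecular dehydrogenative C-H/C-H coupling related to the Fujiwara-Moritani reaction. The pyrrole ring (N1, C2, C3, C3a, C7a) is closed as a five-membered annulation at carbon, by C-C bond formation between the enamine carbon and the arene, with N1-C7a and N1-C2 already in place. No stereocenter is formed. Two selectivities are needed: between the two ortho C-H bonds, the bromine at aniline C3 crowds the C2-H that lies between it and nitrogen, so metalation should go to the open C6-H and give the 5,6-dibromo isomer; between C-H and C-Br, the phosphine-free acidic medium and the excess of Cu(OAc)2 keep palladium divalent, and the absence of base shuts down Ullmann-type coupling of the aryl bromides by monovalent copper.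

Step 3
Reactants: 4 dimethyl 5,6-dibromo-1H-indole-2,3-dicarboxylate
Product: 6 5,6-dibromo-1H-indole-2,3-dicarboxylic acid, via disodium 5,6-dibromo-1H-indole-2,3-dicarboxylate 5 (not isolated)
Conditions: NaOH (aq., 5 equiv), THF/MeOH, 60 °C; then 2 M HCl, 0 °C, pH 2
Reagents that add atoms: sodium hydroxide, [Na+].[OH-]
Why: Saponification (base-mediated acyl substitution) of both methyl esters should give the dicarboxylate, and cold acidification precipitates the diacid before the C3 carboxyl can be lost, the aryl bromides being inert to aqueous hydroxide at this temperature.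

Step 4
Reactants: 6 5,6-dibromo-1H-indole-2,3-dicarboxylic acid
Product: 8 2,3,5,6-tetrabromo-1H-indole, via 3,5,6-tribromo-1H-indole-2-carboxylic acid 7 (not isolated)
Conditions: NBS (2.05 equiv), LiOAc (10 mol %), DMF, 0 °C to rt, dark
Reagents that add atoms: N-bromosuccinimide, O=C1CCC(=O)N1Br
Why: In this electrophilic ipso-bromodecarboxylation (Hunsdiecker-type halodecarboxylation of a heteroaromatic acid), electrophilic bromine from NBS should attack the carboxyl-bearing, enamine-like C3, the 3H-indolium intermediate rearomatises by loss of CO2, and the same sequence at C2 of the 3-bromo acid completes the vicinal dibromide, while the two benzo bromines deactivate C4 and C7 against further bromination.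

**Compound list**
1 | 3,4-dibromoaniline | Nc1ccc(Br)c(Br)c1 | starting material
2 | dimethyl acetylenedicarboxylate (dimethyl but-2-ynedioate) | COC(=O)C#CC(=O)OC | starting material
3 | dimethyl (Z)-2-(3,4-dibromoanilino)but-2-enedioate | COC(=O)/C=C(\Nc1ccc(Br)c(Br)c1)C(=O)OC | intermediate
4 | dimethyl 5,6-dibromo-1H-indole-2,3-dicarboxylate | COC(=O)c1[nH]c2cc(Br)c(Br)cc2c1C(=O)OC | intermediate
5 | disodium 5,6-dibromo-1H-indole-2,3-dicarboxylate | [Na+].[Na+].[O-]C(=O)c1[nH]c2cc(Br)c(Br)cc2c1C(=O)[O-] | intermediate
6 | 5,6-dibromo-1H-indole-2,3-dicarboxylic acid | OC(=O)c1[nH]c2cc(Br)c(Br)cc2c1C(=O)O | intermediate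
7 | 3,5,6-tribromo-1H-indole-2-carboxylic acid | OC(=O)c1[nH]c2cc(Br)c(Br)cc2c1Br | intermediate
8 | 2,3,5,6-tetrabromo-1H-indole | Brc1cc2[nH]c(Br)c(Br)c2cc1Br | target

Total step count: 4
Longest linear sequence: 4 steps (1 to 3 to 4 to 6 to 8)

**Steps most likely to fail**

Step 2. The risks are oxidative addition of zerovalent palladium into the aryl C-Br bonds when reoxidation lags (oligomerisation, protodebromination), slow C-H metalation of the electron-poor dibromoarene, and incomplete discrimination between the two ortho C-H bonds. The fallback introduces the benzo bromines after ring closure. It sets out from 2: commercial aniline (Nc1ccccc1) added to 2 in MeOH should give dimethyl (Z)-2-anilinobut-2-enedioate F1. The same Pd(OAc)2/Cu(OAc)2 cyclization, now with no regiochemical question and no C-Br bond, should give dimethyl 1H-indole-2,3-dicarboxylate F2. Because both pyrrole carbons are blocked and deactivated by the esters, electrophilic bromination (Br2, AcOH, rt to 50 °C) should go to the benzo ring, first para to N1 to give dimethyl 5-bromo-1H-indole-2,3-dicarboxylate F3 and then at C6. The fallback comes back to the route at 4.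

Step 4. After the easy substitution at C3, the C2 carboxyl may resist ipso attack, so that the remaining NBS over-oxidises the 3-bromoindole at C3 (geminal dibromination, then oxindole formation on work-up) or brominates nitrogen. The fallback makes the two C-Br bonds by ordinary C-H bromination. It sets out from 6: protodecarboxylation (Ag2CO3 10 mol %, AcOH, DMSO, 120 °C) should remove the C3 carboxyl first to give 5,6-dibromo-1H-indole-2-carboxylic acid F4, and then the C2 carboxyl through a C2-silver species to give 5,6-dibromo-1H-indole F5. NBS (2.0 equiv, THF, −78 to 0 °C) should then brominate C3 to give 3,5,6-tribromo-1H-indole F6 and go on to C2. The fallback comes back to the route at 8.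

Step 3. Hydrolysis may stall at the half ester, because the C3 ester is a vinylogous carbamate and must be attacked on a molecule that already carries a carboxylate; forcing conditions followed by acidification risk loss of the C3 carboxyl. The fallback replaces the methyl esters by acid-labile esters. It sets out from 1: commercial di-tert-butyl acetylenedicarboxylate (CC(C)(C)OC(=O)C#CC(=O)OC(C)(C)C) in place of 2 should give di-tert-butyl (Z)-2-(3,4-dibromoanilino)but-2-enedioate F7. The oxidative cyclization in its basic variant (Pd(OAc)2 10 mol %, Cu(OAc)2, K2CO3, DMF, 80 to 100 °C), which spares the tert-butyl esters from hot acid, should give di-tert-butyl 5,6-dibromo-1H-indole-2,3-dicarboxylate F8. Trifluoroacetic acid in CH2Cl2 at 0 °C then cleaves both esters by alkyl-oxygen fission, and evaporation leaves the diacid without an aqueous acidification. The fallback comes back to the route at 6.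

**Further compounds**
F1 | step 2 | dimethyl (Z)-2-anilinobut-2-enedioate | COC(=O)/C=C(\Nc1ccccc1)C(=O)OC
F2 | step 2 | dimethyl 1H-indole-2,3-dicarboxylate | COC(=O)c1[nH]c2ccccc2c1C(=O)OC
F3 | step 2 | dimethyl 5-bromo-1H-indole-2,3-dicarboxylate | COC(=O)c1[nH]c2ccc(Br)cc2c1C(=O)OC
F4 | step 4 | 5,6-dibromo-1H-indole-2-carboxylic acid | OC(=O)c1cc2cc(Br)c(Br)cc2[nH]1
F5 | step 4 | 5,6-dibromo-1H-indole | Brc1cc2cc[nH]c2cc1Br
F6 | step 4 | 3,5,6-tribromo-1H-indole | Brc1c[nH]c2cc(Br)c(Br)cc12
F7 | step 3 | di-tert-butyl (Z)-2-(3,4-dibromoanilino)but-2-enedioate | CC(C)(C)OC(=O)/C=C(\Nc1ccc(Br)c(Br)c1)C(=O)OC(C)(C)C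
F8 | step 3 | di-tert-butyl 5,6-dibromo-1H-indole-2,3-dicarboxylate | CC(C)(C)OC(=O)c1[nH]c2cc(Br)c(Br)cc2c1C(=O)OC(C)(C)C
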